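One substrate and one partner went into each product, so both substrates together minus the partner stayed constant in a run, within the catalyst charge. I had to decide whether to charge 0.122 M of partner and leave the catalyst as it was.

in all of them: free catalyst 31 µM

| flask | left-handed substrate | right-handed substrate | partner | remark | time |
|---|---|---|---|---|---|
| blue | 0.061 M | 0.061 M | 0.061 M | run made earlier |  |
| violet | 0.061 M | 0.061 M | 0.091 M | run made earlier |  |
| teal | 0.12 M | 0.12 M | 0.122 M | run made earlier |  |
| flask | 0.061 M | 0.061 M | 0.122 M |  | 5.0 h |

- blue (time / h: left-handed product / %, right-handed product / %): 0.500: 6, 7; 1.00: 10, 8; 1.50: 15, 14; 2.00: 17, 17; 2.50: 18, 15; 3.00: 20, 14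
- violet (time / h: left-handed product / %, right-handed product / %): 0.200: 3, 3; 0.667: 13, 12; 1.00: 15, 17; 1.50: 20, 22; 2.50: 26, 24; 3.00: 28, 27
- teal (time / h: left-handed product / %, right-handed product / %): 0.667: 9, 10; 1.33: 14, 15; 2.00: 22, 20; 2.50: 19, 21; 3.00: 17, 26

(each reading ± 2 percentage points)

- free catalyst is single-handed; left-handed substrate and right-handed substrate are mirror images of each other, charged as a racemate, each of them at the stated concentration
- an excess is below zero if the other one leads

1. excess of left-handed product over right-handed product in the product at 6.0 min
2. excess of left-handed product over right-handed product in the product at 5.0 h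
3. part of the left-handed substrate and right-handed substrate charged together that has reacted at 5.0 h

The decision hung on why blue and teal flattened. Blue's two products together read 34.0 % at 3.00 h, though its partner, the limiting reagent, allowed 50.0 %. If a balance had been reached, product over substrates times partner would have been one number. At 3.00 h I read 26.4 /M in blue and 51.1 /M in violet, and violet's two products together read 50.0 % at 2.50 h and 55.0 % at 3.00 h.

So I divided the rate of partner loss by substrates times partner. The invariant lets this be summed from a single reading, with no time in it. I called the sum the clock: the natural log of partner charge times substrate left, over substrate charge times partner left, divided by substrate charge minus partner charge. With equal charges, it is one over partner left minus one over partner charged. Violet's clock read 17.4 /M at 3.00 h. Blue's read 11.9 /M.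

If the clock stopped at violet's value, the flask would react 68.0 %. If it ran on at violet's pace, the flask would reach 78.0 % by 5.0 h. I expected the upper part of that span, and I charged the partner.

The forecast differed: 64 % reacted at 5.0 h, range 56 % to 74 %, with excesses of 0 % at 6.0 min and 0 % at 5.0 h, since the flattening “suggests a reversible reaction”.

The flask gave excesses of −8.84 % at 6.0 min and −3.28 % at 5.0 h, with 75.5 % reacted at 5.0 h.

    free catalyst → spent catalyst (k = 2.00 × 10⁻⁴ /s)
    partner + catalyst intermediate A → free catalyst + left-handed product (k = 13.0 /M/s)
    partner + catalyst intermediate B → free catalyst + right-handed product (k = 5.60 /M/s)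
    free catalyst + left-handed substrate ⇌ catalyst intermediate A (K = 20.0 /M, k = 71.0 /M/s)
    free catalyst + right-handed substrate ⇌ catalyst intermediate B (K = 41.0 /M, k = 490 /M/s)
    2 free catalyst ⇌ resting dimer, settled at all times (K = 24000 /M)
    left-handed substrate ⇌ right-handed substrate (k = 2.30 × 10⁻⁴ /s)

The flask's clock read 25.2 /M at 5.0 h, against violet's 17.4 /M at 3.00 h. At 5.0 h the flask held 73.9 % of its catalyst as spent catalyst, and the half-life of partner by the step through catalyst intermediate B alone was 14 h, longer than the 5.0 h run. A neighbour flask charged with 0.049 M of partner had reacted 34.9 % at 5.0 h, and its clock read 21.9 /M.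

The readings are simulated on assumed constants; scatter was added.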